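**Retrosynthetic overview**
1. Ring C (the α-methylene-γ-lactone) is cut at C3–Cα: rhodium-carbenoid C–H insertion from an O-2 diazophosphonoacetate, then Horner–Wadsworth–Emmons methylenation. The angelate comes from esterification of the C6 CH2OH.
2. The C6 CH2OH and O-2 are joined as a temporary δ-lactone (ring D). On that bridged spiro-dienone the C10/C9/C8 triad is built by catalytic asymmetric conjugate methylation (C10), Rubottom oxidation (C9) and hydroxyl-directed reduction (C8).
3. Key disconnection: C5–C6 and C7–C8 together, by an intramolecular Diels–Alder reaction of the propiolate ester of (1S)-3-allylidenecyclopentanol. Rings B and D close at once and C2 sets spiro C5.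
4. Enabling feature: the ring-B alkene C6=C7 is flanked by spiro C5 and by C8, and the one-carbon arm on C6 lies on the same face of ring A as O-2. So C6≡C7 can be delivered as an alkynoate tethered to O-2 onto the exocyclic diene C5=C10–C9=C8.
5. Ring order: ring A bought with the C2 stereocentre; rings B and D in step 5; ring D opened in step 11; ring C in step 15.

Key step: step 5

Remark (assumption): spiro[4.5]decane locants are used for the spiro intermediates (ring A = C1–C4 with O on C2 and the later lactone carbon on C3; C5 spiro; ring B = C6–C10 with the CH2O arm on C6, OH on C8 and C9, methyl on C10). Compounds 1, 3, 7, 21 and 23 and both antipodes of the phosphoramidite ligand are taken as commercial, and 5, 6 and 8 are carried as mixtures of the two exocyclic alkene isomers, which converge in step 5.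

Step 1
Reactants: 1 (4R)-4-(tert-butyldimethylsilyloxy)cyclopent-2-en-1-one
Product: 2 (3S)-3-(tert-butyldimethylsilyloxy)cyclopentan-1-one
Conditions: H2 (1 atm), Pd/C, EtOAc, rt
Reagents that add atoms: none
Why: Heterogeneous catalytic hydrogenation of the enone C=C under neutral conditions should leave the β-silyloxy ketone and its stereocentre (bought with 1) untouched.

Step 2
Reactants: 2 (3S)-3-(tert-butyldimethylsilyloxy)cyclopentan-1-one; 3 allyl(triphenyl)phosphonium bromide
Product: 5 tert-butyl(dimethyl){[(1S)-3-(prop-2-en-1-ylidene)cyclopentyl]oxy}silane (both alkene isomers), via oxaphosphetane 4 (not isolated)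
Conditions: 3, n-BuLi, THF, 0 °C; then 2, −78 °C → rt
Reagents that add atoms: allyl(triphenyl)phosphonium bromide 3 (C=CC[P+](c1ccccc1)(c1ccccc1)c1ccccc1.[Br-])
Why: Wittig olefination, in which the semi-stabilised allyl ylide should add through its α-carbon faster than it enolises the ketone and the oxaphosphetane collapses to the 1,3-diene; no stereocentre is formed.

Step 3
Reactants: 5 tert-butyl(dimethyl){[(1S)-3-(prop-2-en-1-ylidene)cyclopentyl]oxy}silane
Product: 6 (1S)-3-(prop-2-en-1-ylidene)cyclopentan-1-ol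
Conditions: HF·pyridine, pyridine, THF, 0 °C → rt
Reagents that add atoms: none
Why: Fluoride-driven silyl ether cleavage, buffered by pyridine, should spare the diene and does not break the C–O bond of the stereocentre.

Step 4
Reactants: 6 (1S)-3-(prop-2-en-1-ylidene)cyclopentan-1-ol; 7 propiolic acid
Product: 8 (1S)-3-(prop-2-en-1-ylidene)cyclopentyl prop-2-ynoate
Conditions: 7, DCC, DMAP (cat.), CH2Cl2, −20 → 0 °C
Reagents that add atoms: propiolic acid 7 (C#CC(=O)O)
Why: Steglich esterification at low temperature should acylate the secondary alcohol with retention before the amine catalyst can add to the ynoate.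

Step 5
Reactants: 8 (1S)-3-(prop-2-en-1-ylidene)cyclopentyl prop-2-ynoate
Product: 9 (2S,5R)-2-hydroxyspiro[4.5]deca-6,9-diene-6-carboxylic acid 2,6-lactone
Conditions: o-dichlorobenzene (0.01 M), BHT (cat.), 180 °C, sealed tube
Reagents that add atoms: none
Why: Thermal concerted [4+2] cycloaddition (intramolecular Diels–Alder reaction) of the propiolate C≡C onto the exocyclic diene C5=C10–C9=C8, the carbonyl-bearing alkyne carbon bonding to C5 and the terminal alkyne carbon to C8; the closest known reaction type is the ester-tethered Diels–Alder cyclisation of dienyl alk-2-ynoates to cyclohexa-1,4-diene-fused lactones. Two rings close: the cyclohexa-1,4-diene ring B by the cycloaddition itself (both σ-bonds formed on one diene face), and the six-membered lactone ring D as the tether ring closed by the C5–C6 bond, bridging C2 and C5 of ring A as a 2-oxabicyclo[3.2.1]octan-3-one. The only new stereocentre, spiro C5, is controlled by the C2 stereocentre, because the four-atom ester tether can reach only the diene face syn to the C2 oxygen, so C6 must end up cis to that oxygen. Regiochemistry is fixed by the same tether (the reverse orientation would need an eight-membered bridged ring), and since C8 is an unsubstituted CH2 terminus both geometric isomers of the exocyclic alkene should give the same adduct. The step needs cycloaddition to win over intermolecular reaction, polymerisation of the propiolate and 1,5-hydrogen shift in the diene; high dilution, the radical inhibitor and the pre-organisation by ring A (which also offsets the s-cis ester penalty) should secure this.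

Step 6
Reactants: 9 (2S,5R)-2-hydroxyspiro[4.5]deca-6,9-diene-6-carboxylic acid 2,6-lactone
Product: 11 (2S,5R)-2-hydroxy-8-oxospiro[4.5]deca-6,9-diene-6-carboxylic acid 2,6-lactone, via allylic tert-butyl peroxide 10 (not isolated)
Conditions: Rh2(cap)4 (dirhodium tetracaprolactamate, cat.), t-BuOOH (70% in water), K2CO3 (cat.), CH2Cl2, rt
Reagents that add atoms: tert-butyl hydroperoxide (CC(C)(C)OO)
Why: Allylic oxidation should take the doubly allylic C8 methylene, the weakest C–H bond, through the mixed peroxide to the cross-conjugated dienone, which cannot aromatise because C5 is quaternary; no stereocentre is formed.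

Step 7
Reactants: 11 (2S,5R)-2-hydroxy-8-oxospiro[4.5]deca-6,9-diene-6-carboxylic acid 2,6-lactone
Product: 13 (2S,5R,10S)-2-hydroxy-10-methyl-8-(trimethylsilyloxy)spiro[4.5]deca-6,8-diene-6-carboxylic acid 2,6-lactone, via methylzinc enolate 12 (not isolated)
Conditions: Cu(OTf)2 (cat.), (R)-BINOL-derived N,N-bis[(S)-1-phenylethyl]phosphoramidite (cat.), Me2Zn, PhMe, −25 °C; then TMSOTf, −25 → 0 °C
Reagents that add atoms: dimethylzinc (C[Zn]C); trimethylsilyl triflate (C[Si](C)(C)OS(=O)(=O)C(F)(F)F)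
Why: Copper-catalysed asymmetric conjugate addition should transfer methyl to C10, the only unsubstituted β-carbon of the dienone, on the face chosen by the ligand (cis to C4 of ring A is required, and the antipodal ligand is the alternative if the sense is opposite, since the bridged substrate offers little bias of its own), and O-silylation fixes the enolate.

Step 8
Reactants: 13 (2S,5R,10S)-2-hydroxy-10-methyl-8-(trimethylsilyloxy)spiro[4.5]deca-6,8-diene-6-carboxylic acid 2,6-lactone
Product: 16 (2S,5R,9S,10R)-2,9-dihydroxy-10-methyl-8-oxospiro[4.5]dec-6-ene-6-carboxylic acid 2,6-lactone, via silyloxy epoxide 14 (not isolated), via α-silyloxy ketone 15 (not isolated)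
Conditions: mCPBA, NaHCO3, CH2Cl2, −20 °C; then 1 M HCl, THF, 0 °C
Reagents that add atoms: 3-chloroperbenzoic acid (OOC(=O)c1cccc(Cl)c1)
Why: Rubottom oxidation, in which the peracid should epoxidise the electron-rich silyl enol ether C8=C9 (not the electron-poor C6=C7) on the face anti to the adjacent C10 methyl, so that silyl migration and acid work-up give the C9 hydroxyl trans to the methyl.

Step 9
Reactants: 16 (2S,5R,9S,10R)-2,9-dihydroxy-10-methyl-8-oxospiro[4.5]dec-6-ene-6-carboxylic acid 2,6-lactone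
Product: 17 (2S,5R,8S,9S,10R)-2,8,9-trihydroxy-10-methylspiro[4.5]dec-6-ene-6-carboxylic acid 2,6-lactone
Conditions: Me4NBH(OAc)3, AcOH, MeCN, −25 °C
Reagents that add atoms: none
Why: Hydroxyl-directed (Evans–Saksena type) 1,2-reduction, in which the borohydride bound to the C9 hydroxyl should deliver hydride to the C8 ketone from the face of that hydroxyl and so set the C8 hydroxyl trans to it.

Step 10
Reactants: 17 (2S,5R,8S,9S,10R)-2,8,9-trihydroxy-10-methylspiro[4.5]dec-6-ene-6-carboxylic acid 2,6-lactone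
Product: 18 (2S,5R,8S,9S,10R)-2-hydroxy-10-methyl-8,9-bis(triethylsilyloxy)spiro[4.5]dec-6-ene-6-carboxylic acid 2,6-lactone
Conditions: TESOTf, 2,6-lutidine, CH2Cl2, −78 → 0 °C
Reagents that add atoms: triethylsilyl triflate (CC[Si](CC)(CC)OS(=O)(=O)C(F)(F)F)
Why: Silyl ether formation with the reactive triflate should cap both secondary hydroxyls of the trans-diol without touching the lactone or any stereocentre.

Step 11
Reactants: 18 (2S,5R,8S,9S,10R)-2-hydroxy-10-methyl-8,9-bis(triethylsilyloxy)spiro[4.5]dec-6-ene-6-carboxylic acid 2,6-lactone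
Product: 20 (2S,5R,8S,9S,10R)-6-(hydroxymethyl)-10-methyl-8,9-bis(triethylsilyloxy)spiro[4.5]dec-6-en-2-ol, via lactol 19 (not isolated)
Conditions: i-Bu2AlH (excess), CH2Cl2, −78 → 0 °C; aq. potassium sodium tartrate
Reagents that add atoms: none
Why: 1,2-Reduction of the unsaturated lactone by the aluminium hydride should open the temporary ring D through the lactol, giving the allylic primary alcohol on C6 and freeing the C2 alcohol with all stereocentres unchanged.

Step 12
Reactants: 20 (2S,5R,8S,9S,10R)-6-(hydroxymethyl)-10-methyl-8,9-bis(triethylsilyloxy)spiro[4.5]dec-6-en-2-ol; 21 angelic acid [(2Z)-2-methylbut-2-enoic acid]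
Product: 22 [(2S,5R,8S,9S,10R)-2-hydroxy-10-methyl-8,9-bis(triethylsilyloxy)spiro[4.5]dec-6-en-6-yl]methyl (2Z)-2-methylbut-2-enoate
Conditions: 21, 2,4,6-trichlorobenzoyl chloride, Et3N, PhMe, rt; then 20, DMAP (cat.), rt
Reagents that add atoms: angelic acid 21 (C/C=C(/C)C(=O)O)
Why: Yamaguchi esterification, in which the mixed anhydride should acylate the unhindered primary allylic alcohol in preference to the secondary C2 alcohol while the mild conditions keep the (Z)-geometry of the angelate.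

Step 13
Reactants: 22 [(2S,5R,8S,9S,10R)-2-hydroxy-10-methyl-8,9-bis(triethylsilyloxy)spiro[4.5]dec-6-en-6-yl]methyl (2Z)-2-methylbut-2-enoate; 23 (diethoxyphosphoryl)acetic acid
Product: 24 [(2S,5R,8S,9S,10R)-2-{[(diethoxyphosphoryl)acetyl]oxy}-10-methyl-8,9-bis(triethylsilyloxy)spiro[4.5]dec-6-en-6-yl]methyl (2Z)-2-methylbut-2-enoate
Conditions: 23, DCC, DMAP (cat.), CH2Cl2, 0 °C → rt
Reagents that add atoms: (diethoxyphosphoryl)acetic acid 23 (CCOP(=O)(OCC)CC(=O)O)
Why: Steglich esterification of the one remaining free (secondary) alcohol should proceed with retention at C2.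

Step 14
Reactants: 24 [(2S,5R,8S,9S,10R)-2-{[(diethoxyphosphoryl)acetyl]oxy}-10-methyl-8,9-bis(triethylsilyloxy)spiro[4.5]dec-6-en-6-yl]methyl (2Z)-2-methylbut-2-enoate
Product: 25 [(2S,5R,8S,9S,10R)-2-{[diazo(diethoxyphosphoryl)acetyl]oxy}-10-methyl-8,9-bis(triethylsilyloxy)spiro[4.5]dec-6-en-6-yl]methyl (2Z)-2-methylbut-2-enoate
Conditions: 4-acetamidobenzenesulfonyl azide, DBU, MeCN, 0 °C
Reagents that add atoms: 4-acetamidobenzenesulfonyl azide (CC(=O)Nc1ccc(cc1)S(=O)(=O)N=[N+]=[N-])
Why: Regitz diazo transfer should occur only at the doubly activated methylene between phosphonate and ester.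

Step 15
Reactants: 25 [(2S,5R,8S,9S,10R)-2-{[diazo(diethoxyphosphoryl)acetyl]oxy}-10-methyl-8,9-bis(triethylsilyloxy)spiro[4.5]dec-6-en-6-yl]methyl (2Z)-2-methylbut-2-enoate
Product: 26 [(1R,3a'S,4S,5S,6R,6a'R)-3'-(diethoxyphosphoryl)-6-methyl-2'-oxo-4,5-bis(triethylsilyloxy)hexahydro-2'H-spiro[cyclohex-2-ene-1,5'-cyclopenta[b]furan]-2-yl]methyl (2Z)-2-methylbut-2-enoate (C3' epimers)
Conditions: Rh2(OAc)4 (cat.), CH2Cl2, reflux, slow addition of 25
Reagents that add atoms: none
Why: Rhodium-carbenoid C–H insertion, in which the carbenoid should insert with retention into the C3–H bond cis to the ester oxygen through a five-membered transition state, giving the cis-fused γ-lactone and setting C3, while the competing C1–H bond is shielded by the neighbouring quaternary C5.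

Step 16
Reactants: 26 [(1R,3a'S,4S,5S,6R,6a'R)-3'-(diethoxyphosphoryl)-6-methyl-2'-oxo-4,5-bis(triethylsilyloxy)hexahydro-2'H-spiro[cyclohex-2-ene-1,5'-cyclopenta[b]furan]-2-yl]methyl (2Z)-2-methylbut-2-enoate
Product: 27 [(1R,3a'R,4S,5S,6R,6a'R)-6-methyl-3'-methylidene-2'-oxo-4,5-bis(triethylsilyloxy)hexahydro-2'H-spiro[cyclohex-2-ene-1,5'-cyclopenta[b]furan]-2-yl]methyl (2Z)-2-methylbut-2-enoate
Conditions: aq. CH2O, K2CO3, THF, 0 °C → rt
Reagents that add atoms: formaldehyde (C=O)
Why: Horner–Wadsworth–Emmons olefination of the α-phosphono lactone with formaldehyde under mild carbonate base should give the exo-methylene group and erase the unneeded stereocentre at the phosphonate carbon.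

Step 17
Reactants: 27 [(1R,3a'R,4S,5S,6R,6a'R)-6-methyl-3'-methylidene-2'-oxo-4,5-bis(triethylsilyloxy)hexahydro-2'H-spiro[cyclohex-2-ene-1,5'-cyclopenta[b]furan]-2-yl]methyl (2Z)-2-methylbut-2-enoate
Product: 28 [(1R,3a'R,4S,5S,6R,6a'R)-4,5-dihydroxy-6-methyl-3'-methylidene-2'-oxohexahydro-2'H-spiro[cyclohex-2-ene-1,5'-cyclopenta[b]furan]-2-yl]methyl (2Z)-2-methylbut-2-enoate (CNP0224912.1)
Conditions: HF·pyridine, pyridine, THF, 0 °C → rt
Reagents that add atoms: none
Why: Fluoride-mediated cleavage of the two triethylsilyl ethers under weakly acidic conditions should spare the α-methylene lactone and the angelate and leave every stereocentre as set.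

**Compound list**
1 | (4R)-4-(tert-butyldimethylsilyloxy)cyclopent-2-en-1-one | CC(C)(C)[Si](C)(C)O[C@@H]1CC(=O)C=C1 | starting material
2 | (3S)-3-(tert-butyldimethylsilyloxy)cyclopentan-1-one | CC(C)(C)[Si](C)(C)O[C@@H]1CC(=O)CC1 | intermediate
3 | allyl(triphenyl)phosphonium bromide | C=CC[P+](c1ccccc1)(c1ccccc1)c1ccccc1.[Br-] | starting material
4 | spiro-oxaphosphetane from 2 and the allyl ylide (diastereomer mixture, not isolated) | CC(C)(C)[Si](C)(C)O[C@@H]1CC2(CC1)OP(c3ccccc3)(c3ccccc3)(c3ccccc3)C2C=C | intermediate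
5 | tert-butyl(dimethyl){[(1S)-3-(prop-2-en-1-ylidene)cyclopentyl]oxy}silane (both alkene isomers) | CC(C)(C)[Si](C)(C)O[C@@H]1CC(=CC=C)CC1 | intermediate
6 | (1S)-3-(prop-2-en-1-ylidene)cyclopentan-1-ol (both alkene isomers) | O[C@@H]1CC(=CC=C)CC1 | intermediate
7 | propiolic acid | C#CC(=O)O | starting material
8 | (1S)-3-(prop-2-en-1-ylidene)cyclopentyl prop-2-ynoate (both alkene isomers) | C#CC(=O)O[C@@H]1CC(=CC=C)CC1 | intermediate
9 | (2S,5R)-2-hydroxyspiro[4.5]deca-6,9-diene-6-carboxylic acid 2,6-lactone | O=C1O[C@@H]2C[C@@]3(CC2)C1=CCC=C3 | intermediate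
10 | (2S,5R)-8-(tert-butylperoxy)-2-hydroxyspiro[4.5]deca-6,9-diene-6-carboxylic acid 2,6-lactone (C8 epimers, not isolated) | O=C1O[C@@H]2C[C@@]3(CC2)C1=CC(OOC(C)(C)C)C=C3 | intermediate
11 | (2S,5R)-2-hydroxy-8-oxospiro[4.5]deca-6,9-diene-6-carboxylic acid 2,6-lactone | O=C1O[C@@H]2C[C@@]3(CC2)C1=CC(=O)C=C3 | intermediate
12 | methylzinc enolate of the (10S)-10-methyl ketone (not isolated) | O=C1O[C@@H]2C[C@@]3(CC2)C1=CC(O[Zn]C)=C[C@@H]3C | intermediate
13 | (2S,5R,10S)-2-hydroxy-10-methyl-8-(trimethylsilyloxy)spiro[4.5]deca-6,8-diene-6-carboxylic acid 2,6-lactone | O=C1O[C@@H]2C[C@@]3(CC2)C1=CC(O[Si](C)(C)C)=C[C@@H]3C | intermediate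
14 | 8,9-epoxide of 13, epoxide oxygen trans to the C10 methyl (not isolated) | O=C1O[C@@H]2C[C@@]3(CC2)C1=C[C@@]4(O[Si](C)(C)C)O[C@H]4[C@@H]3C | intermediate
15 | (2S,5R,9S,10R)-2-hydroxy-10-methyl-8-oxo-9-(trimethylsilyloxy)spiro[4.5]dec-6-ene-6-carboxylic acid 2,6-lactone (not isolated) | O=C1O[C@@H]2C[C@@]3(CC2)C1=CC(=O)[C@@H](O[Si](C)(C)C)[C@@H]3C | intermediate
16 | (2S,5R,9S,10R)-2,9-dihydroxy-10-methyl-8-oxospiro[4.5]dec-6-ene-6-carboxylic acid 2,6-lactone | O=C1O[C@@H]2C[C@@]3(CC2)C1=CC(=O)[C@@H](O)[C@@H]3C | intermediate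
17 | (2S,5R,8S,9S,10R)-2,8,9-trihydroxy-10-methylspiro[4.5]dec-6-ene-6-carboxylic acid 2,6-lactone | O=C1O[C@@H]2C[C@@]3(CC2)C1=C[C@H](O)[C@@H](O)[C@@H]3C | intermediate
18 | (2S,5R,8S,9S,10R)-2-hydroxy-10-methyl-8,9-bis(triethylsilyloxy)spiro[4.5]dec-6-ene-6-carboxylic acid 2,6-lactone | O=C1O[C@@H]2C[C@@]3(CC2)C1=C[C@H](O[Si](CC)(CC)CC)[C@@H](O[Si](CC)(CC)CC)[C@@H]3C | intermediate
19 | bridged lactol from 18 (lactone C=O reduced to CH–OH, lactol epimers, not isolated) | OC1O[C@@H]2C[C@@]3(CC2)C1=C[C@H](O[Si](CC)(CC)CC)[C@@H](O[Si](CC)(CC)CC)[C@@H]3C | intermediate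
20 | (2S,5R,8S,9S,10R)-6-(hydroxymethyl)-10-methyl-8,9-bis(triethylsilyloxy)spiro[4.5]dec-6-en-2-ol | O[C@@H]1C[C@@]2(CC1)C(CO)=C[C@H](O[Si](CC)(CC)CC)[C@@H](O[Si](CC)(CC)CC)[C@@H]2C | intermediate
21 | angelic acid, (2Z)-2-methylbut-2-enoic acid | C/C=C(/C)C(=O)O | starting material
22 | [(2S,5R,8S,9S,10R)-2-hydroxy-10-methyl-8,9-bis(triethylsilyloxy)spiro[4.5]dec-6-en-6-yl]methyl (2Z)-2-methylbut-2-enoate | O[C@@H]1C[C@@]2(CC1)C(COC(=O)/C(C)=C\C)=C[C@H](O[Si](CC)(CC)CC)[C@@H](O[Si](CC)(CC)CC)[C@@H]2C | intermediate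
23 | (diethoxyphosphoryl)acetic acid | CCOP(=O)(OCC)CC(=O)O | starting material
24 | [(2S,5R,8S,9S,10R)-2-{[(diethoxyphosphoryl)acetyl]oxy}-10-methyl-8,9-bis(triethylsilyloxy)spiro[4.5]dec-6-en-6-yl]methyl (2Z)-2-methylbut-2-enoate | CCOP(=O)(OCC)CC(=O)O[C@@H]1C[C@@]2(CC1)C(COC(=O)/C(C)=C\C)=C[C@H](O[Si](CC)(CC)CC)[C@@H](O[Si](CC)(CC)CC)[C@@H]2C | intermediate
25 | [(2S,5R,8S,9S,10R)-2-{[diazo(diethoxyphosphoryl)acetyl]oxy}-10-methyl-8,9-bis(triethylsilyloxy)spiro[4.5]dec-6-en-6-yl]methyl (2Z)-2-methylbut-2-enoate | CCOP(=O)(OCC)C(=[N+]=[N-])C(=O)O[C@@H]1C[C@@]2(CC1)C(COC(=O)/C(C)=C\C)=C[C@H](O[Si](CC)(CC)CC)[C@@H](O[Si](CC)(CC)CC)[C@@H]2C | intermediate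
26 | [(1R,3a'S,4S,5S,6R,6a'R)-3'-(diethoxyphosphoryl)-6-methyl-2'-oxo-4,5-bis(triethylsilyloxy)hexahydro-2'H-spiro[cyclohex-2-ene-1,5'-cyclopenta[b]furan]-2-yl]methyl (2Z)-2-methylbut-2-enoate (C3' epimers) | CCOP(=O)(OCC)C1C(=O)O[C@@H]2C[C@@]3(C[C@H]12)C(COC(=O)/C(C)=C\C)=C[C@H](O[Si](CC)(CC)CC)[C@@H](O[Si](CC)(CC)CC)[C@@H]3C | intermediate
27 | [(1R,3a'R,4S,5S,6R,6a'R)-6-methyl-3'-methylidene-2'-oxo-4,5-bis(triethylsilyloxy)hexahydro-2'H-spiro[cyclohex-2-ene-1,5'-cyclopenta[b]furan]-2-yl]methyl (2Z)-2-methylbut-2-enoate | C=C1C(=O)O[C@@H]2C[C@@]3(C[C@H]12)C(COC(=O)/C(C)=C\C)=C[C@H](O[Si](CC)(CC)CC)[C@@H](O[Si](CC)(CC)CC)[C@@H]3C | intermediate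
28 | [(1R,3a'R,4S,5S,6R,6a'R)-4,5-dihydroxy-6-methyl-3'-methylidene-2'-oxohexahydro-2'H-spiro[cyclohex-2-ene-1,5'-cyclopenta[b]furan]-2-yl]methyl (2Z)-2-methylbut-2-enoate (CNP0224912.1) | C=C1C(=O)O[C@@H]2C[C@@]3(C[C@H]12)C(COC(=O)/C(C)=C\C)=C[C@H](O)[C@@H](O)[C@@H]3C | target

**Totals**
Total step count: 17. Longest linear sequence: 17 steps (1 → 28); the building blocks 3, 7, 21 and 23 are commercial.

**Steps most likely to fail**

Step 5 (key step). The risk is that the terminal propiolate polymerises or decomposes before the cycloaddition occurs, because the diene terminus C5 is fully substituted and the ester tether resists the s-cis conformer. The fallback exchanges the ester tether for an acetal tether and the thermal reaction for a metal-catalysed one. It sets out from alcohol 6, which is transacetalised with 3,3-diethoxyprop-1-yne (PPTS, PhMe, removal of EtOH) to the mixed propargylic acetal F1. This unactivated dienyne should undergo a rhodium-catalysed intramolecular [4+2] cycloaddition ([RhCl(cod)]2, AgSbF6, CH2Cl2, rt; cationic monovalent rhodium, via a rhodacycle) to the bridged cyclic acetal F2, with C6 again delivered to the face of O-2. Jones oxidation (CrO3, H2SO4, acetone, 0 °C) of the acetal C–H bond should then give lactone 9, where the route is rejoined.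

Step 7. The risk is methyl transfer to C7 of the doubly activated C6=C7 bond, or loss of ligand control over the diene face on the rigid bridged dienone. The fallback opens ring D before the dienone is made. It sets out from 9, which is reduced (i-Bu2AlH) to the diol F3 and acetylated (Ac2O, pyridine) to the diacetate F4. Allylic oxidation as in step 6 gives the dienone F5, an ordinary 4,4-disubstituted cyclohexa-2,5-dienone whose only unsubstituted β-carbon is C10 and whose C6=C7 bond is no longer doubly activated. The same copper–phosphoramidite methyl addition with silyl trapping gives the silyl enol ether F6, Rubottom oxidation the hydroxy ketone F7, hydroxyl-directed reduction the diol F8, and silylation (TESOTf, 2,6-lutidine) the bis-silyl ether F9. Methanolysis of both acetates (K2CO3, MeOH) returns diol 20.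

Step 15. The risk is carbenoid insertion into the C1–H bond instead of C3–H, or cyclopropanation of the C6=C7 or angelate alkene. The fallback uses an acceptor-only carbenoid under catalyst control and introduces the methylene afterwards. It sets out from alcohol 22, which is converted (glyoxylic acid chloride p-toluenesulfonylhydrazone, N,N-dimethylaniline; then Et3N) into the diazoacetate F10. The chiral carboxamidate catalyst Rh2(5R-MEPY)4 (dirhodium tetrakis[methyl (5R)-2-oxopyrrolidine-5-carboxylate]), whose ligand sphere steers the site of insertion and disfavours cyclopropanation, should give the cis-fused γ-lactone F11. Aminomethylation of its lithium enolate (LiN(SiMe3)2, THF, −78 °C; dimethyl(methylidene)ammonium iodide) gives the Mannich base F12, and quaternisation–elimination (MeI; NaHCO3) returns the α-methylene lactone 27.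

**Further compounds**
F1 | step 5 | (1S)-1-[(1-ethoxyprop-2-yn-1-yl)oxy]-3-(prop-2-en-1-ylidene)cyclopentane (acetal epimers, both alkene isomers) | C#CC(OCC)O[C@@H]1CC(=CC=C)CC1
F2 | step 5 | bridged cyclic ethyl acetal (C6-CH(OEt)-O-C2) of (2S,5R)-2-hydroxyspiro[4.5]deca-6,9-diene-6-carbaldehyde (acetal epimers) | CCOC1O[C@@H]2C[C@@]3(CC2)C1=CCC=C3
F3 | step 7 | (2S,5R)-6-(hydroxymethyl)spiro[4.5]deca-6,9-dien-2-ol | O[C@@H]1C[C@@]2(CC1)C(CO)=CCC=C2
F4 | step 7 | [(2S,5R)-2-acetoxyspiro[4.5]deca-6,9-dien-6-yl]methyl acetate | CC(=O)O[C@@H]1C[C@@]2(CC1)C(COC(C)=O)=CCC=C2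
F5 | step 7 | [(2S,5R)-2-acetoxy-8-oxospiro[4.5]deca-6,9-dien-6-yl]methyl acetate | CC(=O)O[C@@H]1C[C@@]2(CC1)C(COC(C)=O)=CC(=O)C=C2
F6 | step 7 | [(2S,5R,10S)-2-acetoxy-10-methyl-8-(trimethylsilyloxy)spiro[4.5]deca-6,8-dien-6-yl]methyl acetate | CC(=O)O[C@@H]1C[C@@]2(CC1)C(COC(C)=O)=CC(O[Si](C)(C)C)=C[C@@H]2C
F7 | step 7 | [(2S,5R,9S,10R)-2-acetoxy-9-hydroxy-10-methyl-8-oxospiro[4.5]dec-6-en-6-yl]methyl acetate | CC(=O)O[C@@H]1C[C@@]2(CC1)C(COC(C)=O)=CC(=O)[C@@H](O)[C@@H]2C
F8 | step 7 | [(2S,5R,8S,9S,10R)-2-acetoxy-8,9-dihydroxy-10-methylspiro[4.5]dec-6-en-6-yl]methyl acetate | CC(=O)O[C@@H]1C[C@@]2(CC1)C(COC(C)=O)=C[C@H](O)[C@@H](O)[C@@H]2C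
F9 | step 7 | [(2S,5R,8S,9S,10R)-2-acetoxy-10-methyl-8,9-bis(triethylsilyloxy)spiro[4.5]dec-6-en-6-yl]methyl acetate | CC(=O)O[C@@H]1C[C@@]2(CC1)C(COC(C)=O)=C[C@H](O[Si](CC)(CC)CC)[C@@H](O[Si](CC)(CC)CC)[C@@H]2C
F10 | step 15 | [(2S,5R,8S,9S,10R)-2-(diazoacetoxy)-10-methyl-8,9-bis(triethylsilyloxy)spiro[4.5]dec-6-en-6-yl]methyl (2Z)-2-methylbut-2-enoate | [N-]=[N+]=CC(=O)O[C@@H]1C[C@@]2(CC1)C(COC(=O)/C(C)=C\C)=C[C@H](O[Si](CC)(CC)CC)[C@@H](O[Si](CC)(CC)CC)[C@@H]2C
F11 | step 15 | [(1R,3a'R,4S,5S,6R,6a'R)-6-methyl-2'-oxo-4,5-bis(triethylsilyloxy)hexahydro-2'H-spiro[cyclohex-2-ene-1,5'-cyclopenta[b]furan]-2-yl]methyl (2Z)-2-methylbut-2-enoate | C1C(=O)O[C@@H]2C[C@@]3(C[C@H]12)C(COC(=O)/C(C)=C\C)=C[C@H](O[Si](CC)(CC)CC)[C@@H](O[Si](CC)(CC)CC)[C@@H]3C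
F12 | step 15 | 3'-[(dimethylamino)methyl] derivative of F11 (C3' epimers) | CN(C)CC1C(=O)O[C@@H]2C[C@@]3(C[C@H]12)C(COC(=O)/C(C)=C\C)=C[C@H](O[Si](CC)(CC)CC)[C@@H](O[Si](CC)(CC)CC)[C@@H]3C
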